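## Retrosynthetic overview

1. Feature: one benzene ring (C1–C6) carries three unequal oxygens. O4 on C4 sits between Br–C3 and O5 and is para to the benzylic C7. O5 on C5 lies next to H–C6 and is meta to C7. The third oxygen is on C7. O4 and the C7 oxygen bear SO3H and O5 is free, so a free O4–H para to a leaving group on C7 is a latent para-quinone methide.
2. Endgame: K+/H+ exchange and fluoride cleavage of Si–O5. Before these, both O–S bonds (O4–S and C7O–S) are cut together, leading back to the 5-O-triisopropylsilyl diol 10 and SO3·pyridine 11.
3. Diol 10 comes from aldehyde 9 (NaBH4). O4 and O5 are told apart at the aldehyde stage by the higher acidity of O4–H (para to CHO, ortho to Br): PMB on O4, TIPS on O5, PMB off.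
4. Catechol aldehyde 4 comes from 5-bromovanillin 1 by bromination at the future C2 (para to OMe) followed by O-demethylation.
5. No ring is formed, since the only ring is bought with 1, and the target has no stereocentre.

Key step: step 7

Assumption: the target is taken as drawn, doubly protonated, so the dipotassium salt 15 serves as the storable form and the free acid 16 is liberated from it last; 12 and 13 are drawn in the same protonated form although in pyridine they exist, and 13 is isolated, as pyridinium salts.

## Route

Step 1
Reactants: 1 5-bromovanillin; 2 bromine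
Product: 3 2,3-dibromo-4-hydroxy-5-methoxybenzaldehyde
Conditions: Br2 (1.3 equiv), FeBr3 (5 mol %), AcOH, rt → 45 °C
Reagents that add atoms: bromine (2), BrBr
Why: Electrophilic aromatic bromination should go to the free CH para to the methoxy group (the future C2), because the other free CH is wedged between CHO and OMe and both positions ortho to the phenol are filled; brominating before demethylation spares a catechol from oxidation by Br2.

Step 2
Reactants: 3 2,3-dibromo-4-hydroxy-5-methoxybenzaldehyde
Product: 4 2,3-dibromo-4,5-dihydroxybenzaldehyde
Conditions: BBr3 (2.5 equiv), CH2Cl2, −78 °C → rt; ice–water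
Reagents that add atoms: none
Why: Lewis-acid cleavage of an aryl methyl ether with BBr3, in which boron binds the ether oxygen and bromide removes the methyl group by SN2, while the aryl bromides and the deactivated aldehyde are left alone at or below room temperature.

Step 3
Reactants: 4 2,3-dibromo-4,5-dihydroxybenzaldehyde; 5 4-methoxybenzyl chloride
Product: 6 2,3-dibromo-5-hydroxy-4-[(4-methoxyphenyl)methoxy]benzaldehyde
Conditions: 5 (1.05 equiv), NaHCO3 (1.5 equiv), DMF, 40 °C
Reagents that add atoms: 4-methoxybenzyl chloride (5), COc1ccc(CCl)cc1
Why: Williamson etherification under weak-base control, as known for the 4-O-selective protection of 3,4-dihydroxybenzaldehydes: only O4–H, para to CHO and ortho to Br, is acidic enough for NaHCO3, so only its phenolate is alkylated.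

Step 4
Reactants: 6 2,3-dibromo-5-hydroxy-4-[(4-methoxyphenyl)methoxy]benzaldehyde; 7 triisopropylsilyl chloride
Product: 8 2,3-dibromo-4-[(4-methoxyphenyl)methoxy]-5-(triisopropylsilyloxy)benzaldehyde
Conditions: 7 (1.3 equiv), imidazole (2.5 equiv), DMF, rt
Reagents that add atoms: triisopropylsilyl chloride (7), CC(C)[Si](Cl)(C(C)C)C(C)C
Why: Imidazole-promoted silylation of a phenol: O5–H is the only hydroxyl left and has the small H–C6 on one side, so even the bulky chlorosilane should reach it.

Step 5
Reactants: 8 2,3-dibromo-4-[(4-methoxyphenyl)methoxy]-5-(triisopropylsilyloxy)benzaldehyde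
Product: 9 2,3-dibromo-4-hydroxy-5-(triisopropylsilyloxy)benzaldehyde
Conditions: DDQ (2,3-dichloro-5,6-dicyano-1,4-benzoquinone, 1.5 equiv), CH2Cl2–pH 7 phosphate buffer (10:1), 0 °C → rt
Reagents that add atoms: none
Why: Oxidative cleavage of a 4-methoxybenzyl ether, in which DDQ oxidises the electron-rich anisyl CH2 and water releases 9 and anisaldehyde while the electron-poor dibromobenzaldehyde ring and the Si–O bond stay untouched; the step precedes the reduction because DDQ would oxidise a 4-hydroxybenzyl alcohol.

Step 6
Reactants: 9 2,3-dibromo-4-hydroxy-5-(triisopropylsilyloxy)benzaldehyde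
Product: 10 2,3-dibromo-4-hydroxy-5-(triisopropylsilyloxy)benzyl alcohol
Conditions: NaBH4 (1.5 equiv), THF–EtOH, 0 °C; pH 7 phosphate buffer quench
Reagents that add atoms: none
Why: Borohydride reduction of an aromatic aldehyde, as in vanillin to vanillyl alcohol: C–Br and Si–O bonds are inert at 0 °C, the silyl group has no drive to shift because O4 is both the more crowded site and the better phenoxide, and the buffered quench avoids acid ionisation of the 4-hydroxybenzyl alcohol; no stereocentre arises.

Step 7
Reactants: 10 2,3-dibromo-4-hydroxy-5-(triisopropylsilyloxy)benzyl alcohol; 11 sulfur trioxide pyridine complex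
Product: 13 2,3-dibromo-4-(sulfooxy)-5-(triisopropylsilyloxy)benzyl hydrogen sulfate, via benzylic monosulfate 12 (not isolated)
Conditions: 11 (10 equiv), pyridine–DMF (1:1), 10 added dropwise at 0 °C, then 40 °C; cold aqueous pyridine quench; C18, MeCN–H2O
Reagents that add atoms: sulfur trioxide pyridine complex (11), O=S(=O)=O.c1ccncc1
Why: Each free hydroxyl oxygen attacks the sulfur of the SO3–pyridine adduct, and pyridine departs and takes up the proton, which is the standard O-sulfation of alcohols and phenols with SO3–amine complexes; two O–S bonds (C7O–S and O4–S) form in one flask, no ring closes and no stereocentre arises. The unhindered primary hydroxyl on C7 should react first at 0 °C to give 12, and O4–H, squeezed between Br on C3 and the silyloxy group on C5, should follow with the large excess of 11 on warming, since SO3 is a small electrophile that also sulfates 2,6-disubstituted phenols. The selectivity needed is O4 and the C7 oxygen against O5, and it is secured by the triisopropylsilyl ether, which stays on O5 because that site is less crowded and because O4–H (ortho to Br) is the more acidic phenol, so neither rate nor equilibrium favours a 1,2-silyl shift. The weak point is 12, a 4-hydroxybenzyl sulfate that could lose sulfate to a para-quinone methide; adding 10 to the excess reagent keeps its lifetime short, and in this aprotic medium the leaving group would have to depart as a poorly solvated sulfate dianion. Once O4 is sulfated the para oxygen can no longer push out the C7 sulfate, so 13 should survive isolation as its bis(pyridinium) salt.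

Step 8
Reactants: 13 2,3-dibromo-4-(sulfooxy)-5-(triisopropylsilyloxy)benzyl hydrogen sulfate; 14 potassium fluoride
Product: 15 dipotassium 2,3-dibromo-5-hydroxy-4-(sulfonatooxy)benzyl sulfate
Conditions: KF (8 equiv), MeOH, 0 °C → rt; filtration, C18 desalting (H2O → MeOH–H2O)
Reagents that add atoms: potassium fluoride (14), [K+].[F-]
Why: Fluoride cleavage of an aryl silyl ether: fluoride attacks silicon and expels the O5 phenoxide, sulfate monoester anions do not react with fluoride or methanol at room temperature, the freed O5 is meta to C7 and so cannot push out the benzylic sulfate, and potassium takes the place of pyridinium.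

Step 9
Reactants: 15 dipotassium 2,3-dibromo-5-hydroxy-4-(sulfonatooxy)benzyl sulfate
Product: 16 2,3-dibromo-5-hydroxy-4-(sulfooxy)benzyl hydrogen sulfate (CNP0301961.0)
Conditions: polystyrenesulfonic acid resin (H+ form), H2O, 0–4 °C; eluate freeze-dried at once
Reagents that add atoms: none
Why: Cation exchange on a sulfonic acid resin swaps K+ for H+ without touching any bond to carbon or sulfur, and low temperature with immediate freeze-drying should outrun acid-catalysed hydrolysis of the two sulfate esters.

## Compound list

1 | 5-bromovanillin (3-bromo-4-hydroxy-5-methoxybenzaldehyde) | COc1cc(C=O)cc(Br)c1O | starting material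
2 | bromine | BrBr | starting material
3 | 2,3-dibromo-4-hydroxy-5-methoxybenzaldehyde | COc1cc(C=O)c(Br)c(Br)c1O | intermediate
4 | 2,3-dibromo-4,5-dihydroxybenzaldehyde | O=Cc1cc(O)c(O)c(Br)c1Br | intermediate
5 | 4-methoxybenzyl chloride | COc1ccc(CCl)cc1 | starting material
6 | 2,3-dibromo-5-hydroxy-4-[(4-methoxyphenyl)methoxy]benzaldehyde | O=Cc1cc(O)c(OCc2ccc(OC)cc2)c(Br)c1Br | intermediate
7 | triisopropylsilyl chloride | CC(C)[Si](Cl)(C(C)C)C(C)C | starting material
8 | 2,3-dibromo-4-[(4-methoxyphenyl)methoxy]-5-(triisopropylsilyloxy)benzaldehyde | O=Cc1cc(O[Si](C(C)C)(C(C)C)C(C)C)c(OCc2ccc(OC)cc2)c(Br)c1Br | intermediate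
9 | 2,3-dibromo-4-hydroxy-5-(triisopropylsilyloxy)benzaldehyde | O=Cc1cc(O[Si](C(C)C)(C(C)C)C(C)C)c(O)c(Br)c1Br | intermediate
10 | 2,3-dibromo-4-hydroxy-5-(triisopropylsilyloxy)benzyl alcohol | OCc1cc(O[Si](C(C)C)(C(C)C)C(C)C)c(O)c(Br)c1Br | intermediate
11 | sulfur trioxide pyridine complex | O=S(=O)=O.c1ccncc1 | starting material
12 | 2,3-dibromo-4-hydroxy-5-(triisopropylsilyloxy)benzyl hydrogen sulfate (not isolated) | O=S(=O)(O)OCc1cc(O[Si](C(C)C)(C(C)C)C(C)C)c(O)c(Br)c1Br | intermediate
13 | 2,3-dibromo-4-(sulfooxy)-5-(triisopropylsilyloxy)benzyl hydrogen sulfate (handled as bis(pyridinium) salt) | O=S(=O)(O)OCc1cc(O[Si](C(C)C)(C(C)C)C(C)C)c(OS(=O)(=O)O)c(Br)c1Br | intermediate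
14 | potassium fluoride | [K+].[F-] | starting material
15 | dipotassium 2,3-dibromo-5-hydroxy-4-(sulfonatooxy)benzyl sulfate | [K+].[K+].[O-]S(=O)(=O)OCc1cc(O)c(OS(=O)(=O)[O-])c(Br)c1Br | intermediate
16 | 2,3-dibromo-5-hydroxy-4-(sulfooxy)benzyl hydrogen sulfate | O=S(=O)(O)OCc1cc(O)c(OS(=O)(=O)O)c(Br)c1Br | target

Total step count: 9. Longest linear sequence: 9 steps (from 1).

## Steps most likely to fail

**Step 7.**
- Risk: sulfation of the crowded O4 may lag behind that of the C7 oxygen. The monosulfated stage could then live long enough to lose sulfate by para-quinone methide formation and be captured by pyridine. Forcing the reaction may also let SO3 insert into the O5–Si bond.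
- Fallback: the two sulfates are installed one after the other, with the aldehyde masking C7.
- Setting out from 9, the acidic O4 phenol is sulfated as its triethylammonium phenolate with 11 and Et3N in DMF. Heating is allowed here because no benzylic leaving group is present. This gives 2,3-dibromo-4-formyl-6-(triisopropylsilyloxy)phenyl hydrogen sulfate F1.
- NaBH4 in aqueous EtOH reduces the aldehyde of this salt to 2,3-dibromo-4-(hydroxymethyl)-6-(triisopropylsilyloxy)phenyl hydrogen sulfate F2.
- The unhindered primary alcohol is then sulfated with 11 in pyridine at 0 °C, and the route is rejoined at 13. A 4-hydroxybenzyl sulfate never exists on this path.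

**Step 9.**
- Risk: the dilute acidic eluate has to be concentrated. Acid-catalysed hydrolysis of the aryl sulfate and solvolysis of the benzylic sulfate may speed up as the acid becomes more concentrated.
- Fallback: precipitation metathesis in a small volume replaces column exchange.
- Setting out from 15, Ba(OAc)2 in a little water followed by EtOH should deposit barium 2,3-dibromo-5-hydroxy-4-(sulfonatooxy)benzyl sulfate F3, while KOAc stays in the aqueous ethanol.
- A suspension of this salt in ice water is titrated with exactly one equivalent of dilute H2SO4, and BaSO4 is spun off.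
- The concentrated metal-free supernatant is 16, which needs little or no concentration.

**Step 5.**
- Risk: the oxidation may stall, because the aryloxy oxygen of an electron-poor ring gives little support to the developing benzylic cation. Long exposure to DDQ and water may also erode the silyl ether.
- Fallback: the PMB group is avoided altogether.
- Setting out from 4, both phenols are silylated with triisopropylsilyl triflate and 2,6-lutidine in CH2Cl2 to give 2,3-dibromo-4,5-bis(triisopropylsilyloxy)benzaldehyde F4.
- Brief treatment with K2CO3 in aqueous DMF at 0 °C should remove only the O4 silyl group. The O4 phenoxide (para to CHO, ortho to Br) is the better leaving group and its silyl group is the more strained.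
- An isomer cleaved at the wrong oxygen would drift to the same compound by base-mediated 1,2-silyl shift. The route is rejoined at 9, and steps 3 to 5 are bypassed.

## Further compounds

F1 | step 7 | 2,3-dibromo-4-formyl-6-(triisopropylsilyloxy)phenyl hydrogen sulfate | O=Cc1cc(O[Si](C(C)C)(C(C)C)C(C)C)c(OS(=O)(=O)O)c(Br)c1Br
F2 | step 7 | 2,3-dibromo-4-(hydroxymethyl)-6-(triisopropylsilyloxy)phenyl hydrogen sulfate | OCc1cc(O[Si](C(C)C)(C(C)C)C(C)C)c(OS(=O)(=O)O)c(Br)c1Br
F3 | step 9 | barium 2,3-dibromo-5-hydroxy-4-(sulfonatooxy)benzyl sulfate | [Ba+2].[O-]S(=O)(=O)OCc1cc(O)c(OS(=O)(=O)[O-])c(Br)c1Br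
F4 | step 5 | 2,3-dibromo-4,5-bis(triisopropylsilyloxy)benzaldehyde | O=Cc1cc(O[Si](C(C)C)(C(C)C)C(C)C)c(O[Si](C(C)C)(C(C)C)C(C)C)c(Br)c1Br
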